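The route rests on disconnecting the C3–C4 bond of the pyranone ring (O1, C2, C3, C4, C4a, C8a) that carries the trans 2,3-dimethyl pair between the ring oxygen and the ketone. A carbene-catalysed hydroacylation adds the formyl C–H of a benzaldehyde across the vinyl group of its ortho (S)-but-3-en-2-yl ether; this one operation closes the ring, creates the C4 ketone and the C3 methyl group, and keeps C2 as set in the ether. The precursor is a fully substituted benzaldehyde flanked by that ether and a MOM ether, bearing prenyl, methoxy and an (R)-hexanoate side chain held as an allyl ester, and is built from a dihydrocoumarin.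

Key step: step 9

Remark on numbering: lactones 3–13 are numbered as chroman-2-ones (O1, C2 carbonyl, C4 bearing propyl); compounds 16–19 are numbered as chroman-4-ones.

Remark on step 2 (assumption): the antipode of the bisphosphine that gives the 4R lactone is assigned by analogy; if the first run should give the 4S lactone, the other antipode, also commercial, is used.

Remark on design: the acid is carried as an allyl ester so that no strong acid has to meet the prenyl alkene at the end, and the butenyl ether is made while the lactone still masks the second ortho oxygen, so only one phenol is ever free at each etherification.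

Step 1
Reactants: 1 3,5-dimethoxyphenol; 2 ethyl 3-oxohexanoate
Product: 3 5,7-dimethoxy-4-propyl-2H-chromen-2-one
Conditions: CH3SO3H (neat), 0 °C → rt
Reagents that add atoms: none
Why: Pechmann condensation, in which acid-promoted ester exchange with the phenol, ring closure onto the ortho carbon and dehydration should give the coumarin, the symmetry of 1 allowing only one regioisomer.

Step 2
Reactants: 3 5,7-dimethoxy-4-propyl-2H-chromen-2-one
Product: 4 (R)-5,7-dimethoxy-4-propylchroman-2-one
Conditions: Cu(OAc)2·H2O (3 mol %), (S)-DTBM-SEGPHOS (3 mol %), HSiMe(OEt)2 (2 equiv), t-BuOH (2 equiv), toluene, 0 °C → rt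
Reagents that add atoms: none
Why: Asymmetric conjugate reduction with bisphosphine-bound CuH, a known reaction of 4-substituted coumarins, in which hydride is delivered to one face of C4 under control of the chiral ligand and sets the R centre, while tert-butanol protonates the enolate quickly so that the lactone carbonyl is not reduced further.

Step 3
Reactants: 4 (R)-5,7-dimethoxy-4-propylchroman-2-one
Product: 6 (R)-5,7-dimethoxy-2-oxo-4-propylchroman-8-carbaldehyde, via aryl iminium chloride 5 (not isolated)
Conditions: [Me2N=CHCl]Cl (1.5 equiv), DMF, 0 → 60 °C; then H2O, rt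
Reagents that add atoms: (chloromethylene)dimethyliminium chloride, C[N+](C)=CCl.[Cl-]; water, O
Why: Vilsmeier–Haack formylation, in which the chloroiminium ion should attack C8 because it is para to the 5-methoxy group, ortho to the 7-methoxy group and less crowded than C6 (which lies between two methoxy groups), and water then hydrolyses iminium salt 5 to the aldehyde.

Step 4
Reactants: 6 (R)-5,7-dimethoxy-2-oxo-4-propylchroman-8-carbaldehyde
Product: 8 (R)-7-hydroxy-5-methoxy-2-oxo-4-propylchroman-8-carbaldehyde, via aryloxy dichloroborane 7 (not isolated)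
Conditions: BCl3 (1.2 equiv), CH2Cl2, −78 → 0 °C; then H2O
Reagents that add atoms: none
Why: Chelation-controlled aryl methyl ether cleavage, in which BCl3 binds between the formyl oxygen and the adjacent 7-methoxy oxygen so that chloride removes only that methyl group, while the 5-methoxy group para to the aldehyde and the lactone are not chelated and should survive at or below 0 °C.

Step 5
Reactants: 8 (R)-7-hydroxy-5-methoxy-2-oxo-4-propylchroman-8-carbaldehyde
Product: 9 (R)-7-hydroxy-6-iodo-5-methoxy-2-oxo-4-propylchroman-8-carbaldehyde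
Conditions: NIS (1.05 equiv), TsOH·H2O (10 mol %), MeCN, 0 °C → rt, dark
Reagents that add atoms: N-iodosuccinimide, O=C1CCC(=O)N1I
Why: Electrophilic aromatic iodination, which should occur at C6 because it is the only ring C–H left and is activated by the ortho phenol and the ortho methoxy group.

Step 6
Reactants: 9 (R)-7-hydroxy-6-iodo-5-methoxy-2-oxo-4-propylchroman-8-carbaldehyde; 10 tributyl(3-methylbut-2-en-1-yl)stannane
Product: 11 (R)-7-hydroxy-5-methoxy-6-(3-methylbut-2-enyl)-2-oxo-4-propylchroman-8-carbaldehyde
Conditions: Pd(PPh3)4 (5 mol %), DMF, 90 °C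
Reagents that add atoms: none
Why: Stille coupling, in which zerovalent palladium inserts into the aryl C–I bond, the prenyl group is transferred from tin and reductive elimination at the less hindered allyl terminus should give the linear prenyl arene, the free phenol, aldehyde and lactone being tolerated under these neutral conditions.

Step 7
Reactants: 11 (R)-7-hydroxy-5-methoxy-6-(3-methylbut-2-enyl)-2-oxo-4-propylchroman-8-carbaldehyde; 12 (R)-but-3-en-2-ol
Product: 13 (R)-7-[(S)-but-3-en-2-yloxy]-5-methoxy-6-(3-methylbut-2-enyl)-2-oxo-4-propylchroman-8-carbaldehyde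
Conditions: PPh3 (1.5 equiv), DIAD (1.5 equiv), THF, 0 °C → rt
Reagents that add atoms: none
Why: Mitsunobu etherification, in which the only free and fairly acidic phenol displaces the activated (R)-alcohol by SN2 attack with inversion, setting the S configuration of the ether carbon that later becomes C2.

Step 8
Reactants: 13 (R)-7-[(S)-but-3-en-2-yloxy]-5-methoxy-6-(3-methylbut-2-enyl)-2-oxo-4-propylchroman-8-carbaldehyde
Product: 15 allyl (R)-3-[4-((S)-but-3-en-2-yloxy)-3-formyl-6-methoxy-2-(methoxymethoxy)-5-(3-methylbut-2-enyl)phenyl]hexanoate, via sodium aryloxide allyl ester 14 (not isolated)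
Conditions: allyl alcohol (3 equiv), NaH (1.1 equiv), THF, 0 °C; then MOMCl (1.5 equiv), 0 °C → rt
Reagents that add atoms: allyl alcohol, C=CCO; chloromethyl methyl ether, COCCl
Why: Transesterification followed by O-alkylation in one flask, in which allyloxide opens the activated aryl lactone essentially irreversibly because the 2-formylphenoxide of 14 is the far better leaving group, and this single phenoxide is then capped by MOMCl without touching the benzylic stereocentre.

Step 9
Reactants: 15 allyl (R)-3-[4-((S)-but-3-en-2-yloxy)-3-formyl-6-methoxy-2-(methoxymethoxy)-5-(3-methylbut-2-enyl)phenyl]hexanoate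
Product: 17 allyl (R)-3-[(2S,3S)-7-methoxy-5-(methoxymethoxy)-2,3-dimethyl-8-(3-methylbut-2-enyl)-4-oxochroman-6-yl]hexanoate, via cis C3 epimer 16 (not isolated)
Conditions: 2-mesityl-6,7-dihydro-5H-pyrrolo[2,1-c][1,2,4]triazol-2-ium tetrafluoroborate (20 mol %), DBU (40 mol %), degassed 1,4-dioxane, 80 °C, under argon
Reagents that add atoms: none
Why: DBU frees the carbene from the triazolium salt, the carbene adds to the aldehyde of 15 and proton transfer gives a nucleophilic enaminol; its carbinol carbon bonds to the internal vinyl carbon while its O–H proton passes to the terminal CH2 in a five-membered, ene-like transition state, and loss of the carbene then releases the ketone. The closest known reaction is the carbene-catalysed intramolecular hydroacylation of unactivated alkenes in 2-allyloxybenzaldehydes to 3-methylchroman-4-ones, applied here to an ether with a methyl branch and an aldehyde with a second ortho oxygen substituent. The pyranone ring (O1, C2, C3, C4, C4a, C8a) closes in the 6-exo-trig mode by forming the C3–C4 bond. C2 keeps the S configuration of the ether, and the new C3 centre is set under thermodynamic control: whatever cis epimer 16 forms, DBU epimerises the carbon alpha to the ketone to the trans (2S,3S) isomer 17 with both methyl groups equatorial. The step needs reaction at the terminal vinyl group only and a stable C2: the prenyl and allyl ester alkenes cannot reach the acyl carbon in a small-ring geometry, both positions ortho to the ether oxygen are substituted so a Claisen shift has no productive outlet, and the doubly ortho-substituted aldehyde resists benzoin dimerisation. Moderate temperature and sub-stoichiometric base limit ring opening by retro-oxa-Michael elimination.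

Step 10
Reactants: 17 allyl (R)-3-[(2S,3S)-7-methoxy-5-(methoxymethoxy)-2,3-dimethyl-8-(3-methylbut-2-enyl)-4-oxochroman-6-yl]hexanoate
Product: 18 allyl (R)-3-[(2S,3S)-5-hydroxy-7-methoxy-2,3-dimethyl-8-(3-methylbut-2-enyl)-4-oxochroman-6-yl]hexanoate
Conditions: 3 M aq. HCl, THF, 40 °C
Reagents that add atoms: none
Why: Acid-catalysed acetal hydrolysis, in which the MOM ether next to the C4 carbonyl is especially labile, so dilute aqueous acid should free the hydrogen-bonded C5 phenol without harming the prenyl alkene, and any partial hydrolysis of the allyl ester only anticipates step 11.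

Step 11
Reactants: 18 allyl (R)-3-[(2S,3S)-5-hydroxy-7-methoxy-2,3-dimethyl-8-(3-methylbut-2-enyl)-4-oxochroman-6-yl]hexanoate
Product: 19 (R)-3-[(2S,3S)-5-hydroxy-7-methoxy-2,3-dimethyl-8-(3-methylbut-2-enyl)-4-oxochroman-6-yl]hexanoic acid
Conditions: Pd(PPh3)4 (5 mol %), morpholine (5 equiv), THF, rt; acidic work-up (pH 3)
Reagents that add atoms: none
Why: Tsuji–Trost deallylation, in which Pd(PPh3)4 cleaves the allyl–oxygen bond of the ester and morpholine takes up the allyl group, freeing the acid under neutral conditions that should not epimerise C2 or C3 or touch the prenyl group.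

Compound list
1 | 3,5-dimethoxyphenol | COc1cc(O)cc(OC)c1 | starting material
2 | ethyl 3-oxohexanoate | CCCC(=O)CC(=O)OCC | starting material
3 | 5,7-dimethoxy-4-propyl-2H-chromen-2-one | CCCC1=CC(=O)Oc2cc(OC)cc(OC)c12 | intermediate
4 | (R)-5,7-dimethoxy-4-propylchroman-2-one | CCC[C@@H]1CC(=O)Oc2cc(OC)cc(OC)c21 | intermediate
5 | N-{[(R)-5,7-dimethoxy-2-oxo-4-propylchroman-8-yl]methylidene}-N-methylmethanaminium chloride | CCC[C@@H]1CC(=O)Oc2c(C=[N+](C)C)c(OC)cc(OC)c21.[Cl-] | intermediate
6 | (R)-5,7-dimethoxy-2-oxo-4-propylchroman-8-carbaldehyde | CCC[C@@H]1CC(=O)Oc2c(C=O)c(OC)cc(OC)c21 | intermediate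
7 | (R)-7-(dichloroboranyloxy)-5-methoxy-2-oxo-4-propylchroman-8-carbaldehyde | CCC[C@@H]1CC(=O)Oc2c(C=O)c(OB(Cl)Cl)cc(OC)c21 | intermediate
8 | (R)-7-hydroxy-5-methoxy-2-oxo-4-propylchroman-8-carbaldehyde | CCC[C@@H]1CC(=O)Oc2c(C=O)c(O)cc(OC)c21 | intermediate
9 | (R)-7-hydroxy-6-iodo-5-methoxy-2-oxo-4-propylchroman-8-carbaldehyde | CCC[C@@H]1CC(=O)Oc2c(C=O)c(O)c(I)c(OC)c21 | intermediate
10 | tributyl(3-methylbut-2-en-1-yl)stannane | CCCC[Sn](CCCC)(CCCC)CC=C(C)C | starting material
11 | (R)-7-hydroxy-5-methoxy-6-(3-methylbut-2-enyl)-2-oxo-4-propylchroman-8-carbaldehyde | CCC[C@@H]1CC(=O)Oc2c(C=O)c(O)c(CC=C(C)C)c(OC)c21 | intermediate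
12 | (R)-but-3-en-2-ol | C=C[C@@H](C)O | starting material
13 | (R)-7-[(S)-but-3-en-2-yloxy]-5-methoxy-6-(3-methylbut-2-enyl)-2-oxo-4-propylchroman-8-carbaldehyde | CCC[C@@H]1CC(=O)Oc2c(C=O)c(O[C@@H](C)C=C)c(CC=C(C)C)c(OC)c21 | intermediate
14 | sodium 6-[(R)-1-(allyloxy)-1-oxohexan-3-yl]-3-[(S)-but-3-en-2-yloxy]-2-formyl-5-methoxy-4-(3-methylbut-2-enyl)phenolate | CCC[C@H](CC(=O)OCC=C)c1c([O-])c(C=O)c(O[C@@H](C)C=C)c(CC=C(C)C)c1OC.[Na+] | intermediate
15 | allyl (R)-3-[4-((S)-but-3-en-2-yloxy)-3-formyl-6-methoxy-2-(methoxymethoxy)-5-(3-methylbut-2-enyl)phenyl]hexanoate | CCC[C@H](CC(=O)OCC=C)c1c(OCOC)c(C=O)c(O[C@@H](C)C=C)c(CC=C(C)C)c1OC | intermediate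
16 | allyl (R)-3-[(2S,3R)-7-methoxy-5-(methoxymethoxy)-2,3-dimethyl-8-(3-methylbut-2-enyl)-4-oxochroman-6-yl]hexanoate | CCC[C@H](CC(=O)OCC=C)c1c(OCOC)c2c(c(CC=C(C)C)c1OC)O[C@@H](C)[C@@H](C)C2=O | intermediate
17 | allyl (R)-3-[(2S,3S)-7-methoxy-5-(methoxymethoxy)-2,3-dimethyl-8-(3-methylbut-2-enyl)-4-oxochroman-6-yl]hexanoate | CCC[C@H](CC(=O)OCC=C)c1c(OCOC)c2c(c(CC=C(C)C)c1OC)O[C@@H](C)[C@H](C)C2=O | intermediate
18 | allyl (R)-3-[(2S,3S)-5-hydroxy-7-methoxy-2,3-dimethyl-8-(3-methylbut-2-enyl)-4-oxochroman-6-yl]hexanoate | CCC[C@H](CC(=O)OCC=C)c1c(O)c2c(c(CC=C(C)C)c1OC)O[C@@H](C)[C@H](C)C2=O | intermediate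
19 | (R)-3-[(2S,3S)-5-hydroxy-7-methoxy-2,3-dimethyl-8-(3-methylbut-2-enyl)-4-oxochroman-6-yl]hexanoic acid | CCC[C@H](CC(=O)O)c1c(O)c2c(c(CC=C(C)C)c1OC)O[C@@H](C)[C@H](C)C2=O | target

Total step count: 11. Longest linear sequence: 11 steps (1 → 19); building blocks 2, 10 and 12 enter as purchased.

Steps most likely to fail

Step 9. The carbene may add too slowly to the aldehyde between two ortho oxygen substituents, or the ene-like bond formation may stall on the methyl-branched ether; prolonged heating with base would then erode C2 by ring opening and reclosure. The fallback sets out from 15 and comes back at 17, and makes the same C3–C4 bond by a 6-exo acyl radical cyclisation. Pinnick oxidation of 15 (NaClO2, NaH2PO4, 2-methylbut-2-ene, t-BuOH–H2O, rt) should give 5-[(R)-1-(allyloxy)-1-oxohexan-3-yl]-2-[(S)-but-3-en-2-yloxy]-4-methoxy-6-(methoxymethoxy)-3-(3-methylbut-2-enyl)benzoic acid F1. Diphenyl diselenide and PBu3 in CH2Cl2 should convert it into Se-phenyl 5-[(R)-1-(allyloxy)-1-oxohexan-3-yl]-2-[(S)-but-3-en-2-yloxy]-4-methoxy-6-(methoxymethoxy)-3-(3-methylbut-2-enyl)benzenecarboselenoate F2. Slow addition of Bu3SnH with AIBN in benzene at 80 °C should generate the aroyl radical, which closes onto the internal vinyl carbon; hydrogen transfer to the primary radical and a short DBU treatment at rt to equilibrate C3 should then give 17.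

Step 7. The hindered, hydrogen-bonded phenol may react sluggishly, and SN2′ attack or ionisation of the activated allylic alcohol may lead to the linear crotyl ether or to loss of enantiomeric purity at the ether carbon. The fallback sets out from 11 and comes back at 13, and replaces the chiral-pool displacement by catalytic asymmetric allylic etherification. Phenol 11 and achiral (E)-but-2-enyl methyl carbonate with Pd2(dba)3·CHCl3 and an enantiopure diaminocyclohexane-derived bisphosphine ligand in CH2Cl2 at rt should give the branched (S)-ether 13 directly, the ligand antipode fixing the configuration. No new compound is made on this detour (F0).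

Step 2. Hydride delivery to the electron-rich C4, which is crowded by the neighbouring 5-methoxy group, may be slow or poorly face-selective, and forcing it may over-reduce the lactone. The fallback sets out from 1 and comes back at 4, and creates the stereocentre by C–C instead of C–H bond formation. Phenol 1 and propiolic acid with Pd(OAc)2 in CF3CO2H at rt should give 5,7-dimethoxy-2H-chromen-2-one F3 by hydroarylation and lactonisation. Copper-catalysed asymmetric conjugate addition of n-PrMgBr (CuBr·SMe2, an enantiopure ferrocenyl bisphosphine of the Josiphos family, t-BuOMe, −72 °C) should then place the propyl group at C4 and give 4.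

Further compounds
F1 | step 9 | 5-[(R)-1-(allyloxy)-1-oxohexan-3-yl]-2-[(S)-but-3-en-2-yloxy]-4-methoxy-6-(methoxymethoxy)-3-(3-methylbut-2-enyl)benzoic acid | CCC[C@H](CC(=O)OCC=C)c1c(OCOC)c(C(=O)O)c(O[C@@H](C)C=C)c(CC=C(C)C)c1OC
F2 | step 9 | Se-phenyl 5-[(R)-1-(allyloxy)-1-oxohexan-3-yl]-2-[(S)-but-3-en-2-yloxy]-4-methoxy-6-(methoxymethoxy)-3-(3-methylbut-2-enyl)benzenecarboselenoate | CCC[C@H](CC(=O)OCC=C)c1c(OCOC)c(C(=O)[Se]c2ccccc2)c(O[C@@H](C)C=C)c(CC=C(C)C)c1OC
F0 | step 7 | none | none
F3 | step 2 | 5,7-dimethoxy-2H-chromen-2-one | COc1cc(OC)c2ccc(=O)oc2c1
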